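**Plan**

- Numbering of the target naphthalene: C1 (aryl), C2 (vanillyl CH2), C3 (OH), C4 (H), C4a, C5–C7 (OMe, OH, OMe), C8 (H), C8a. The enabling feature is C4, a bare CH between the hydroxyl carbon C3 and the ring-fusion carbon C4a of ring B. Removing it leaves a 3-aryl-2-benzylinden-1-one whose carbonyl carbon is C3 and whose ring carbon C4a has methoxy groups ortho and para to it.
- Retrosynthesis: the three phenols are masked as isopropyl ethers. C3–C4 and C4–C4a are cut together (one-carbon excision) to the indenone. The benzyl C–C bond is cut to an aldehyde plus a 3-arylindan-1-one (aldol, then alkene shift). The indanone is cut at the acyl–aryl bond (Friedel–Crafts) and at the C3–aryl bond (conjugate addition), back to syringaldehyde, Meldrum's acid and an aryl bromide.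
- Forward: ring A comes intact from syringaldehyde, and the five-membered ring closes by Friedel–Crafts acylation ortho/para to its methoxy groups. The benzyl arm is attached by aldol condensation and the double bond is moved into the ring. The five-membered ring is then enlarged by one carbon to aromatic ring B, and BCl3 frees the three phenols.
- Stereochemistry: the target has no stereocentre, so none has to be set.

Key step: step 9

Remark: compounds 8, 9, 10, 13 and 15 carry sp3 stereocentres that form racemic (9 as a diastereomer mixture). All are erased by compound 14 or 16, so no stereocontrol is planned.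

**Route**

Step 1
Reactants: 1 syringaldehyde (4-hydroxy-3,5-dimethoxybenzaldehyde)
Product: 2 4-isopropoxy-3,5-dimethoxybenzaldehyde
Conditions: iPrBr, K2CO3, DMF, 70 °C
Reagents that add atoms: 2-bromopropane, CC(C)Br
Why: Williamson etherification of the acidic para-formyl phenol should be clean in DMF, and the isopropyl ether is chosen because BCl3 later removes it beside methyl ethers.

Step 2
Reactants: 2 4-isopropoxy-3,5-dimethoxybenzaldehyde; 3 Meldrum's acid (2,2-dimethyl-1,3-dioxane-4,6-dione)
Product: 4 5-(4-isopropoxy-3,5-dimethoxybenzylidene)-2,2-dimethyl-1,3-dioxane-4,6-dione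
Conditions: piperidine (cat.), AcOH (cat.), toluene, 50 °C
Reagents that add atoms: none
Why: Knoevenagel condensation of a non-enolisable aryl aldehyde with the strongly C–H acidic Meldrum's acid should give the doubly activated alkene, which needs no E/Z control.

Step 3
Reactants: 5 4-bromo-3-methoxyphenol
Product: 6 1-bromo-4-isopropoxy-2-methoxybenzene
Conditions: iPrBr, K2CO3, DMF, 70 °C
Reagents that add atoms: 2-bromopropane, CC(C)Br
Why: Williamson etherification fixes the 4-isopropoxy-2-methoxy pattern relative to the bromine, which becomes the carbon nucleophile.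

Step 4
Reactants: 6 1-bromo-4-isopropoxy-2-methoxybenzene; 4 5-(4-isopropoxy-3,5-dimethoxybenzylidene)-2,2-dimethyl-1,3-dioxane-4,6-dione
Product: 8 5-[(4-isopropoxy-3,5-dimethoxyphenyl)(4-isopropoxy-2-methoxyphenyl)methyl]-2,2-dimethyl-1,3-dioxane-4,6-dione (racemic), via aryl Grignard reagent 7 (not isolated)
Conditions: Mg, THF, reflux (I2 cat.); then 4, THF, −20 to 0 °C; then 1 M HCl
Reagents that add atoms: none
Why: Grignard formation followed by uncatalysed conjugate addition to the alkylidene Meldrum's acid should give the diarylmethyl adduct, since the 1,4-position is the only electrophilic site of this doubly activated acceptor; the new diarylmethine centre forms racemic and is erased later.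

Step 5
Reactants: 8 5-[(4-isopropoxy-3,5-dimethoxyphenyl)(4-isopropoxy-2-methoxyphenyl)methyl]-2,2-dimethyl-1,3-dioxane-4,6-dione
Product: 10 3-(4-isopropoxy-2-methoxyphenyl)-6-isopropoxy-5,7-dimethoxyindan-1-one (racemic), via 1-oxoindane-2-carboxylic acid 9 (not isolated)
Conditions: Sc(OTf)3 (10 mol %), MeNO2, 100 °C
Reagents that add atoms: none
Why: Sc(OTf)3-catalysed intramolecular Friedel–Crafts acylation with the Meldrum's acid as acyl donor should close the five-membered ring at the syringyl carbon that is ortho to one methoxy and para to the other (the other aryl ring offers only a position meta to both its oxygens), and loss of acetone and CO2 then gives the indanone with the carbonyl next to the methoxy-bearing carbon.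

Step 6
Reactants: 11 vanillin (4-hydroxy-3-methoxybenzaldehyde)
Product: 12 4-isopropoxy-3-methoxybenzaldehyde
Conditions: iPrBr, K2CO3, DMF, 70 °C
Reagents that add atoms: 2-bromopropane, CC(C)Br
Why: Williamson etherification protects the vanillyl phenol in the same form as the other two.

Step 7
Reactants: 10 3-(4-isopropoxy-2-methoxyphenyl)-6-isopropoxy-5,7-dimethoxyindan-1-one; 12 4-isopropoxy-3-methoxybenzaldehyde
Product: 13 (E)-2-(4-isopropoxy-3-methoxybenzylidene)-3-(4-isopropoxy-2-methoxyphenyl)-6-isopropoxy-5,7-dimethoxyindan-1-one (racemic)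
Conditions: KOH (0.3 equiv), EtOH, 25 °C, Ar
Reagents that add atoms: none
Why: Claisen–Schmidt (crossed aldol) condensation should be unambiguous because C2 is the only enolisable carbon and the aldehyde cannot enolise, and E1cB dehydration should give the E-benzylidene ketone.

Step 8
Reactants: 13 (E)-2-(4-isopropoxy-3-methoxybenzylidene)-3-(4-isopropoxy-2-methoxyphenyl)-6-isopropoxy-5,7-dimethoxyindan-1-one
Product: 14 3-(4-isopropoxy-2-methoxyphenyl)-2-(4-isopropoxy-3-methoxybenzyl)-6-isopropoxy-5,7-dimethoxy-1H-inden-1-one
Conditions: RhCl3·3H2O (10 mol %), EtOH, reflux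
Reagents that add atoms: none
Why: Rhodium hydride addition–elimination isomerisation, known for turning 2-benzylidene cyclic ketones into the endocyclic 2-benzyl enones, should move the double bond into the ring, driven by the tetrasubstituted aryl-conjugated alkene and relief of allylic strain; the C3 stereocentre disappears here.

Step 9
Reactants: 14 3-(4-isopropoxy-2-methoxyphenyl)-2-(4-isopropoxy-3-methoxybenzyl)-6-isopropoxy-5,7-dimethoxy-1H-inden-1-one
Product: 16 4-(4-isopropoxy-2-methoxyphenyl)-3-(4-isopropoxy-3-methoxybenzyl)-7-isopropoxy-6,8-dimethoxynaphthalen-2-ol (the free hydroxyl is C3–OH in the plan numbering), via alpha-silyl naphthalenone 15 (not isolated)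
Conditions: TMSCHN2 (2 equiv), BF3·OEt2 (1.2 equiv), CH2Cl2, −78 to −20 °C; aq. NaHCO3; then 1 M HCl, THF, 25 °C
Reagents that add atoms: trimethylsilyldiazomethane, C[Si](C)(C)C=[N+]=[N-]
Why: Proposed new method: BF3 coordination to the indenone carbonyl (indenone C1, naphthalene C3) lets the nucleophilic carbon of trimethylsilyldiazomethane add to C=O, and in the resulting β-oxido diazonium ion the electron-rich ring carbon (indenone C7a, naphthalene C4a) shifts to the diazo carbon as N2 leaves, a Tiffeneau–Demjanov-type 1,2-shift that creates the C3–C4 and C4–C4a bonds. The closest known reaction is the Lewis-acid-promoted trimethylsilyldiazomethane homologation of 1-indanones and other aryl ketones to the one-carbon-larger ketones by aryl migration; its use on a 2,3-disubstituted indenone is the untested part. Ring B is not closed end to end but arises by enlargement of the five-membered ring through this 1,2-aryl shift, after which the α-silyl dienone 15 loses silicon and enolises to the aromatic naphthol. No lasting stereocentre is formed, because the silyl-bearing carbon of 15 becomes the aromatic C4–H. The step needs migration of the aryl carbon and not of the vinylic C2, addition to the carbonyl and not 1,3-dipolar addition across the enone, and a single insertion: the migrating carbon has methoxy groups ortho and para to it and so the higher migratory aptitude, the tetrasubstituted C2=C3 bond is shielded by its aryl and benzyl groups while BF3 activates only the carbonyl, and the naphthol product has no ketone left to react again.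

Step 10
Reactants: 16 4-(4-isopropoxy-2-methoxyphenyl)-3-(4-isopropoxy-3-methoxybenzyl)-7-isopropoxy-6,8-dimethoxynaphthalen-2-ol
Product: 17 4-(4-hydroxy-2-methoxyphenyl)-3-(4-hydroxy-3-methoxybenzyl)-6,8-dimethoxynaphthalene-2,7-diol (target)
Conditions: BCl3 (1 M in CH2Cl2, 6 equiv), CH2Cl2, −78 to 0 °C; then H2O
Reagents that add atoms: none
Why: BCl3-mediated dealkylation should cleave the three secondary isopropyl aryl ethers through their more stable carbocation-like pathway at low temperature and leave the four methyl ethers, none of which sits next to a chelating carbonyl.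

**Compound list**

1 | syringaldehyde (4-hydroxy-3,5-dimethoxybenzaldehyde) | COc1cc(C=O)cc(OC)c1O | starting material
2 | 4-isopropoxy-3,5-dimethoxybenzaldehyde | COc1cc(C=O)cc(OC)c1OC(C)C | intermediate
3 | Meldrum's acid (2,2-dimethyl-1,3-dioxane-4,6-dione) | CC1(C)OC(=O)CC(=O)O1 | starting material
4 | 5-(4-isopropoxy-3,5-dimethoxybenzylidene)-2,2-dimethyl-1,3-dioxane-4,6-dione | COc1cc(C=C2C(=O)OC(C)(C)OC2=O)cc(OC)c1OC(C)C | intermediate
5 | 4-bromo-3-methoxyphenol | COc1cc(O)ccc1Br | starting material
6 | 1-bromo-4-isopropoxy-2-methoxybenzene | COc1cc(OC(C)C)ccc1Br | intermediate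
7 | (4-isopropoxy-2-methoxyphenyl)magnesium bromide (not isolated) | COc1cc(OC(C)C)ccc1[Mg]Br | intermediate
8 | 5-[(4-isopropoxy-3,5-dimethoxyphenyl)(4-isopropoxy-2-methoxyphenyl)methyl]-2,2-dimethyl-1,3-dioxane-4,6-dione (racemic) | COc1cc(C(c2ccc(OC(C)C)cc2OC)C2C(=O)OC(C)(C)OC2=O)cc(OC)c1OC(C)C | intermediate
9 | 3-(4-isopropoxy-2-methoxyphenyl)-6-isopropoxy-5,7-dimethoxy-1-oxoindane-2-carboxylic acid (diastereomer mixture, not isolated) | O=C1C(C(=O)O)C(c2ccc(OC(C)C)cc2OC)c2cc(OC)c(OC(C)C)c(OC)c12 | intermediate
10 | 3-(4-isopropoxy-2-methoxyphenyl)-6-isopropoxy-5,7-dimethoxyindan-1-one (racemic) | O=C1CC(c2ccc(OC(C)C)cc2OC)c2cc(OC)c(OC(C)C)c(OC)c12 | intermediate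
11 | vanillin (4-hydroxy-3-methoxybenzaldehyde) | COc1cc(C=O)ccc1O | starting material
12 | 4-isopropoxy-3-methoxybenzaldehyde | COc1cc(C=O)ccc1OC(C)C | intermediate
13 | (E)-2-(4-isopropoxy-3-methoxybenzylidene)-3-(4-isopropoxy-2-methoxyphenyl)-6-isopropoxy-5,7-dimethoxyindan-1-one (racemic) | O=C1/C(=C/c2ccc(OC(C)C)c(OC)c2)C(c2ccc(OC(C)C)cc2OC)c2cc(OC)c(OC(C)C)c(OC)c12 | intermediate
14 | 3-(4-isopropoxy-2-methoxyphenyl)-2-(4-isopropoxy-3-methoxybenzyl)-6-isopropoxy-5,7-dimethoxy-1H-inden-1-one | O=C1C(Cc2ccc(OC(C)C)c(OC)c2)=C(c2ccc(OC(C)C)cc2OC)c2cc(OC)c(OC(C)C)c(OC)c12 | intermediate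
15 | 3-(4-isopropoxy-3-methoxybenzyl)-4-(4-isopropoxy-2-methoxyphenyl)-7-isopropoxy-6,8-dimethoxy-1-(trimethylsilyl)naphthalen-2(1H)-one (racemic, not isolated) | O=C1C(Cc2ccc(OC(C)C)c(OC)c2)=C(c2ccc(OC(C)C)cc2OC)c2cc(OC)c(OC(C)C)c(OC)c2C1[Si](C)(C)C | intermediate
16 | 4-(4-isopropoxy-2-methoxyphenyl)-3-(4-isopropoxy-3-methoxybenzyl)-7-isopropoxy-6,8-dimethoxynaphthalen-2-ol | COc1cc(Cc2c(O)cc3c(OC)c(OC(C)C)c(OC)cc3c2-c2ccc(OC(C)C)cc2OC)ccc1OC(C)C | intermediate
17 | 4-(4-hydroxy-2-methoxyphenyl)-3-(4-hydroxy-3-methoxybenzyl)-6,8-dimethoxynaphthalene-2,7-diol | COc1cc(Cc2c(O)cc3c(OC)c(O)c(OC)cc3c2-c2ccc(O)cc2OC)ccc1O | target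

**Count**

Total steps: 10. Longest linear sequence: 8 (steps 1, 2, 4, 5, 7, 8, 9, 10).

**Steps most likely to fail**

1. Step 9 (proposed new method). The vinylic carbon C2 may migrate in place of the aryl carbon, the diazoalkane may add across the enone as a 1,3-dipole, or it may fail to add to a carbonyl that is deactivated by its ortho and para methoxy donors. The fallback uses the documented substrate class, a saturated 1-indanone. It sets out from 13: hydrogenation of the exocyclic alkene (H2, Pd/C, EtOAc) should give 2-(4-isopropoxy-3-methoxybenzyl)-3-(4-isopropoxy-2-methoxyphenyl)-6-isopropoxy-5,7-dimethoxyindan-1-one F1 as a cis/trans mixture. Homologation with TMSCHN2 and BF3·OEt2 in CH2Cl2 at −78 °C, with aryl migration and desilylation on work-up, should give 4-(4-isopropoxy-2-methoxyphenyl)-3-(4-isopropoxy-3-methoxybenzyl)-7-isopropoxy-6,8-dimethoxy-3,4-dihydronaphthalen-2(1H)-one F2. Dehydrogenation of this 2-tetralone with DDQ in dioxane should aromatise ring B and return to the route at 16.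

2. Step 8. The alkene shift may stall or stop at an exo/endo equilibrium mixture, or rhodium hydride addition at the hindered C2 may be too slow. The fallback replaces the isomerisation by a reduction–oxidation pair that places the double bond by hydride abstraction at C3. It sets out from 13: 1,4-hydrosilylation (Et3SiH, RhCl(PPh3)3 cat., benzene, 60 °C) should give triethyl{[1-(4-isopropoxy-2-methoxyphenyl)-2-(4-isopropoxy-3-methoxybenzyl)-5-isopropoxy-4,6-dimethoxy-1H-inden-3-yl]oxy}silane F3. Oxidation of this silyl enol ether with DDQ and 2,6-lutidine in CH2Cl2 at 0 °C should remove the doubly benzylic C3 hydride, lose the silyl group and return to the route at 14.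

3. Step 5. The Lewis acid may ionise the benzhydryl–Meldrum's acid C–C bond to a donor-stabilised diarylmethyl cation, which would alkylate other arenes instead of the acyl transfer taking place. The fallback separates decarboxylation from ring closure. It sets out from 8: hydrolytic decarboxylation in pyridine/H2O at reflux should give 3-(4-isopropoxy-3,5-dimethoxyphenyl)-3-(4-isopropoxy-2-methoxyphenyl)propanoic acid F4. Mixed-anhydride Friedel–Crafts cyclisation (TFAA, CH2Cl2, 0 to 25 °C) onto the activated syringyl ring should then return to the route at 10.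

**Further compounds**

F1 | step 9 | 2-(4-isopropoxy-3-methoxybenzyl)-3-(4-isopropoxy-2-methoxyphenyl)-6-isopropoxy-5,7-dimethoxyindan-1-one (cis/trans mixture, racemic) | O=C1C(Cc2ccc(OC(C)C)c(OC)c2)C(c2ccc(OC(C)C)cc2OC)c2cc(OC)c(OC(C)C)c(OC)c12
F2 | step 9 | 4-(4-isopropoxy-2-methoxyphenyl)-3-(4-isopropoxy-3-methoxybenzyl)-7-isopropoxy-6,8-dimethoxy-3,4-dihydronaphthalen-2(1H)-one (diastereomer mixture, racemic) | O=C1Cc2c(OC)c(OC(C)C)c(OC)cc2C(c2ccc(OC(C)C)cc2OC)C1Cc1ccc(OC(C)C)c(OC)c1
F3 | step 8 | triethyl{[1-(4-isopropoxy-2-methoxyphenyl)-2-(4-isopropoxy-3-methoxybenzyl)-5-isopropoxy-4,6-dimethoxy-1H-inden-3-yl]oxy}silane (racemic) | CC[Si](CC)(CC)OC1=C(Cc2ccc(OC(C)C)c(OC)c2)C(c2ccc(OC(C)C)cc2OC)c2cc(OC)c(OC(C)C)c(OC)c12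
F4 | step 5 | 3-(4-isopropoxy-3,5-dimethoxyphenyl)-3-(4-isopropoxy-2-methoxyphenyl)propanoic acid (racemic) | COc1cc(C(CC(=O)O)c2ccc(OC(C)C)cc2OC)cc(OC)c1OC(C)C
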